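## Retrosynthetic overview

1. The quinone is unmasked last. Target 33 comes from the protected bis-indolyl hydroquinone 30 by N-detosylation, MOM cleavage and Ag2O oxidation.
2. The strategy rests on one feature. In indole A the carbocycle C3a–C4–C5–C6–C7–C7a carries hydrogen at C4, C5 and C6, and its only substituent is the prenyl group on C7, next to C7a. The ring is therefore cut at C5–C6 and grown on a pyrrole: 30 comes from 28 by 6π closure of the triene CH2=C(prenyl)–C5=C4(pyrrole)–CH=CH–OMe, followed by loss of MeOH.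
3. Precursor 28 comes from 4,5-dibromopyrrole 17 by two Suzuki couplings, first at C5 (dienyl boronate 22) and then at C4 ((E)-methoxyvinyl boronate 27). Both bromines are placed while the inert vinyl of the tert-prenyl group is the only alkene present.
4. Dibromide 17 comes from pyrrole 14, made by Paal–Knorr closure of keto aldehyde 13. Compound 13 arises from α-arylation of ketone 7 with the symmetric dibromide 4 (from bromanilic acid), then prenylation and ozonolysis. Indole B enters by Suzuki coupling with 15.
5. Ring order: the central arene and indole B are bought, the pyrrole ring of indole A forms in step 8, and the benzene ring of indole A forms in step 17.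

Key step: step 17

Remark: the target has no stereocentre. Compounds 11, 12, 13 and 29 are racemic and lose their single stereocentre on aromatisation. The hindered aryl–heteroaryl axes are taken as not configurationally fixed. Pyrrole numbering throughout is N1, C2 (tert-prenyl), C3 (aryl), C4, C5.

## Route

Step 1
Reactants: 1 bromanilic acid
Product: 2 2,5-dibromo-3,6-dimethoxy-1,4-benzoquinone
Conditions: MeI (excess), Ag2O, CHCl3, rt, dark
Reagents that add atoms: methyl iodide, CI
Why: The two strongly acidic vinylogous carboxylic OH groups should be O-methylated as their silver salts (silver-oxide-mediated Williamson-type alkylation) without touching the C–Br bonds or the quinone.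

Step 2
Reactants: 2 2,5-dibromo-3,6-dimethoxy-1,4-benzoquinone
Product: 3 2,5-dibromo-3,6-dimethoxybenzene-1,4-diol
Conditions: Na2S2O4, EtOAc–H2O, rt
Reagents that add atoms: none
Why: Dithionite reduction of a quinone to its hydroquinone is a mild two-electron process that leaves the aryl bromides and methyl ethers intact.

Step 3
Reactants: 3 2,5-dibromo-3,6-dimethoxybenzene-1,4-diol
Product: 4 1,4-dibromo-2,5-dimethoxy-3,6-bis(methoxymethoxy)benzene
Conditions: NaH, MOMCl, DMF, 0 °C → rt, Ar
Reagents that add atoms: chloromethyl methyl ether, COCCl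
Why: Williamson-type alkylation of the bis-phenoxide gives MOM ethers that withstand bases, palladium catalysis, ozone and heat and leave under mild acid at the end.

Step 4
Reactants: 5 2,2-dimethylbut-3-enoic acid
Product: 7 3,3-dimethylpent-4-en-2-one, via dilithium gem-diolate 6 (not isolated)
Conditions: MeLi (2.2 equiv), Et2O, 0 °C; inverse quench into cold aq. NH4Cl
Reagents that add atoms: methyllithium, [Li]C
Why: Addition of methyllithium to the lithium carboxylate stops at the gem-diolate, which collapses to the methyl ketone only on quenching, and the quaternary α-carbon prevents the alkene from moving into conjugation.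

Step 5
Reactants: 4 1,4-dibromo-2,5-dimethoxy-3,6-bis(methoxymethoxy)benzene (1.5 equiv); 7 3,3-dimethylpent-4-en-2-one
Product: 8 1-[4-bromo-2,5-dimethoxy-3,6-bis(methoxymethoxy)phenyl]-3,3-dimethylpent-4-en-2-one
Conditions: Pd2(dba)3 (2.5 mol %), XPhos (6 mol %), K3PO4, toluene, 90 °C
Reagents that add atoms: none
Why: In this Buchwald–Hartwig ketone α-arylation the methyl group is the only enolisable site, and the more acidic product rests as its enolate, which makes the ring too electron-rich for a second oxidative addition, so mono-coupling of the symmetric dibromide should prevail.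

Step 6
Reactants: 8 1-[4-bromo-2,5-dimethoxy-3,6-bis(methoxymethoxy)phenyl]-3,3-dimethylpent-4-en-2-one; 9 prenyl bromide
Product: 11 (±)-5-[4-bromo-2,5-dimethoxy-3,6-bis(methoxymethoxy)phenyl]-3,3,8-trimethylnona-1,7-dien-4-one, via potassium enolate 10 (not isolated)
Conditions: KHMDS, THF, −78 °C; then 9, −78 → 0 °C
Reagents that add atoms: none
Why: C-alkylation of the single possible benzylic enolate with a soft, very reactive allylic bromide (SN2) should be clean, and the new stereocentre forms as a racemate that is erased in step 8.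

Step 7
Reactants: 11 (±)-5-[4-bromo-2,5-dimethoxy-3,6-bis(methoxymethoxy)phenyl]-3,3,8-trimethylnona-1,7-dien-4-one
Product: 13 (±)-3-[4-bromo-2,5-dimethoxy-3,6-bis(methoxymethoxy)phenyl]-5,5-dimethyl-4-oxohept-6-enal, via secondary ozonide 12 (not isolated)
Conditions: O3 (1 equiv, Sudan red 7B end point), CH2Cl2, −78 °C; then Me2S, −78 °C → rt
Reagents that add atoms: ozone, [O-][O+]=O
Why: In this chemoselective ozonolysis the electron-rich trisubstituted alkene reacts far faster than the hindered, inductively deactivated vinyl group beside the quaternary carbon, so the prenyl unit serves as a masked CH2CHO group.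

Step 8
Reactants: 13 (±)-3-[4-bromo-2,5-dimethoxy-3,6-bis(methoxymethoxy)phenyl]-5,5-dimethyl-4-oxohept-6-enal
Product: 14 3-[4-bromo-2,5-dimethoxy-3,6-bis(methoxymethoxy)phenyl]-2-(2-methylbut-3-en-2-yl)-1H-pyrrole
Conditions: NH4OAc (10 equiv), EtOH–AcOH (20:1), 70 °C, Ar
Reagents that add atoms: ammonium acetate, CC(=O)[O-].[NH4+]
Why: In this Paal–Knorr pyrrole synthesis ammonia condenses first with the aldehyde and the nitrogen then attacks the hindered ketone intramolecularly, as in known closures to 2-tert-alkylpyrroles, which places the crowded C2 and C3 groups on the ring at once.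

Step 9
Reactants: 14 3-[4-bromo-2,5-dimethoxy-3,6-bis(methoxymethoxy)phenyl]-2-(2-methylbut-3-en-2-yl)-1H-pyrrole; 15 1-tosylindole-3-boronic acid (1.6 equiv)
Product: 16 3-{2,5-dimethoxy-3,6-bis(methoxymethoxy)-4-[2-(2-methylbut-3-en-2-yl)-1H-pyrrol-3-yl]phenyl}-1-tosylindole
Conditions: Pd(OAc)2 (5 mol %), SPhos (10 mol %), K3PO4, toluene–H2O (10:1), 90 °C
Reagents that add atoms: none
Why: This Suzuki–Miyaura coupling acts on the only C–Br bond left, and the bulky electron-rich biaryl phosphine is the established answer to di-ortho-alkoxy, electron-rich aryl bromides and tolerates the free pyrrole N–H.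

Step 10
Reactants: 16 3-{2,5-dimethoxy-3,6-bis(methoxymethoxy)-4-[2-(2-methylbut-3-en-2-yl)-1H-pyrrol-3-yl]phenyl}-1-tosylindole
Product: 17 3-{4-[4,5-dibromo-2-(2-methylbut-3-en-2-yl)-1H-pyrrol-3-yl]-2,5-dimethoxy-3,6-bis(methoxymethoxy)phenyl}-1-tosylindole
Conditions: NBS (2.05 equiv), THF, −78 → −20 °C, dark
Reagents that add atoms: N-bromosuccinimide, O=C1CCC(=O)N1Br
Why: Electrophilic aromatic bromination fills the two free pyrrole positions, while the N-sulfonylindole, the fully substituted arene and the neopentyl-type vinyl group are far less nucleophilic, and it is done here because the prenyl and methylene alkenes that would compete for bromine are not yet present.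

Step 11
Reactants: 18 2,3-dibromopropene; 19 2-methylprop-1-enylmagnesium bromide
Product: 20 2-bromo-5-methylhexa-1,4-diene
Conditions: CuI (5 mol %), THF, 0 °C → rt
Reagents that add atoms: none
Why: Copper-catalysed allylic substitution by the Grignard reagent replaces only the allylic bromide (SN2 and SN2' give the same product) and leaves the vinylic bromide as the handle.

Step 12
Reactants: 20 2-bromo-5-methylhexa-1,4-diene
Product: 22 4,4,5,5-tetramethyl-2-(5-methylhexa-1,4-dien-2-yl)-1,3,2-dioxaborolane, via alkenylmagnesium bromide 21 (not isolated)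
Conditions: Mg turnings, THF, 40 °C; then 2-isopropoxy-4,4,5,5-tetramethyl-1,3,2-dioxaborolane, −78 °C → rt; aq. NH4Cl
Reagents that add atoms: 2-isopropoxy-4,4,5,5-tetramethyl-1,3,2-dioxaborolane, CC(C)OB1OC(C)(C)C(C)(C)O1
Why: Grignard formation from a 2-bromo-1-alkene and borylation with an alkoxyboronate is the standard entry to 1,1-disubstituted alkenyl pinacol boronates and leaves the skipped diene unchanged.

Step 13
Reactants: 17 3-{4-[4,5-dibromo-2-(2-methylbut-3-en-2-yl)-1H-pyrrol-3-yl]-2,5-dimethoxy-3,6-bis(methoxymethoxy)phenyl}-1-tosylindole; 22 4,4,5,5-tetramethyl-2-(5-methylhexa-1,4-dien-2-yl)-1,3,2-dioxaborolane (1.05 equiv)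
Product: 23 3-{4-[4-bromo-2-(2-methylbut-3-en-2-yl)-5-(5-methylhexa-1,4-dien-2-yl)-1H-pyrrol-3-yl]-2,5-dimethoxy-3,6-bis(methoxymethoxy)phenyl}-1-tosylindole
Conditions: Pd(PPh3)4 (5 mol %), K2CO3, 1,4-dioxane–H2O (5:1), 65 °C
Reagents that add atoms: none
Why: In this site-selective Suzuki–Miyaura coupling zerovalent palladium inserts first into the C–Br bond alpha to nitrogen, as known for 2,3-dibromopyrroles and 2,3-dibromoindoles, and the C4 bromide is also shielded by the twisted hexasubstituted arene, so one equivalent of boronate should deliver the C5 dienyl arm that fixes the later C7 prenyl position.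

Step 14
Reactants: 24 chloroacetaldehyde dimethyl acetal
Product: 26 methoxyacetylene, via sodium methoxyacetylide 25 (not isolated)
Conditions: NaNH2 (3.2 equiv), liq. NH3, −33 °C; then sat. aq. NaCl, −70 °C → rt, distilled into a cold trap
Reagents that add atoms: none
Why: Base-induced double elimination of HCl and MeOH from an α-chloro acetal is the classical preparation of alkoxyacetylenes, with the acetylide salt protecting the product until the quench.

Step 15
Reactants: 26 methoxyacetylene
Product: 27 (E)-2-(2-methoxyvinyl)-4,4,5,5-tetramethyl-1,3,2-dioxaborolane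
Conditions: pinacolborane (1.05 equiv), Cp2Zr(H)Cl (5 mol %), CH2Cl2, 0 °C → rt
Reagents that add atoms: pinacolborane, B1OC(C)(C)C(C)(C)O1
Why: Zirconium-catalysed syn-hydroboration of the terminal alkoxyalkyne puts boron on the terminal carbon and thereby sets the (E) geometry, as in the known preparation of the ethoxy analogue.

Step 16
Reactants: 23 3-{4-[4-bromo-2-(2-methylbut-3-en-2-yl)-5-(5-methylhexa-1,4-dien-2-yl)-1H-pyrrol-3-yl]-2,5-dimethoxy-3,6-bis(methoxymethoxy)phenyl}-1-tosylindole; 27 (E)-2-(2-methoxyvinyl)-4,4,5,5-tetramethyl-1,3,2-dioxaborolane (2 equiv)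
Product: 28 3-{2,5-dimethoxy-3,6-bis(methoxymethoxy)-4-[4-[(E)-2-methoxyvinyl]-2-(2-methylbut-3-en-2-yl)-5-(5-methylhexa-1,4-dien-2-yl)-1H-pyrrol-3-yl]phenyl}-1-tosylindole
Conditions: Pd(OAc)2 (5 mol %), SPhos (10 mol %), K3PO4, THF–H2O (10:1), 55 °C; Et3N-deactivated silica
Reagents that add atoms: none
Why: Suzuki–Miyaura coupling proceeds with retention of the alkene geometry, the electron-rich bulky phosphine forces oxidative addition at the shielded C4–Br bond, and an excess of the fast-transmetalating alkenyl boronate at moderate temperature should outrun side reactions and premature ring closure.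

Step 17
Reactants: 28 3-{2,5-dimethoxy-3,6-bis(methoxymethoxy)-4-[4-[(E)-2-methoxyvinyl]-2-(2-methylbut-3-en-2-yl)-5-(5-methylhexa-1,4-dien-2-yl)-1H-pyrrol-3-yl]phenyl}-1-tosylindole
Product: 30 3-{2,5-dimethoxy-3,6-bis(methoxymethoxy)-4-[2-(2-methylbut-3-en-2-yl)-7-(3-methylbut-2-enyl)-1H-indol-3-yl]phenyl}-1-tosylindole, via 5-methoxy-5,6-dihydroindole 29 (not isolated)
Conditions: 1,2-dichlorobenzene (0.02 M), BHT (10 mol %), Ar, base-washed sealed tube, 160 °C; PPTS (5 mol %) after cooling to 60 °C to complete MeOH loss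
Reagents that add atoms: none
Why: On heating, the s-cis,s-cis conformer of the triene C6H2=C7(prenyl)–C7a=C3a–C4H=C5H(OMe) (indole numbering, C7a=C3a being the pyrrole C5=C4 bond) undergoes a thermally allowed disrotatory 6π electrocyclisation that joins the exocyclic methylene carbon to the methoxy-bearing carbon (new C5–C6 bond) and closes the six-membered carbocycle as dihydroindole 29. Compound 29 has given up the pyrrole sextet and its methoxy group is allylic and conjugated with the nitrogen through C4=C3a–C3=C2, so ionisation at C5 and loss of a C6 proton expel methanol and give the indole irreversibly without any oxidant. The closest known reaction type is the electrocyclisation–aromatisation of 2,3-dialkenylpyrroles to indoles and of 2,3-dialkenylindoles to carbazoles, including cases in which an alkoxy group leaves. The only new stereocentre, C5 of 29, forms as a racemate and is destroyed by the elimination, so no stereocontrol is needed. The step needs chemoselectivity among five C=C units, which the substrate secures because only the three named bonds are conjugated, whereas the prenyl and tert-prenyl alkenes are insulated by sp3 carbons and can react only by slower ene or cycloaddition paths. The free N–H leaves room for the prenyl CH2 in the reactive conformer, and the CH2 terminus and the (E)-enol ether turn only hydrogen inward, which keeps the barrier low, while dilution, BHT and exclusion of acid and oxygen suppress polymerisation.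

Step 18
Reactants: 30 3-{2,5-dimethoxy-3,6-bis(methoxymethoxy)-4-[2-(2-methylbut-3-en-2-yl)-7-(3-methylbut-2-enyl)-1H-indol-3-yl]phenyl}-1-tosylindole
Product: 31 3-[4-(1H-indol-3-yl)-2,5-dimethoxy-3,6-bis(methoxymethoxy)phenyl]-2-(2-methylbut-3-en-2-yl)-7-(3-methylbut-2-enyl)-1H-indole
Conditions: Mg turnings (15 equiv), MeOH–THF (3:1), ultrasound, rt
Reagents that add atoms: none
Why: Dissolving-metal (single-electron) cleavage of the N–S bond of an N-sulfonylindole by magnesium in methanol is mild and does not reduce isolated alkenes or affect MOM ethers.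

Step 19
Reactants: 31 3-[4-(1H-indol-3-yl)-2,5-dimethoxy-3,6-bis(methoxymethoxy)phenyl]-2-(2-methylbut-3-en-2-yl)-7-(3-methylbut-2-enyl)-1H-indole
Product: 33 target quinone CNP0163342.0, via hydroquinone 32 (not isolated)
Conditions: HCl (1.25 M in MeOH)–THF (1:1), 0 °C → rt, Ar; NaHCO3, extraction; then Ag2O, Na2SO4, CH2Cl2, rt
Reagents that add atoms: none
Why: Acid-catalysed acetal exchange with methanol removes aryl MOM ethers under conditions that prenylated arenes are known to survive, and the air-sensitive electron-rich hydroquinone is oxidised at once by Ag2O, a two-electron oxidant that spares free indoles and alkenes.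

## Compound list

1 | bromanilic acid (2,5-dibromo-3,6-dihydroxy-1,4-benzoquinone) | O=C1C(Br)=C(O)C(=O)C(Br)=C1O | starting material
2 | 2,5-dibromo-3,6-dimethoxy-1,4-benzoquinone | O=C1C(Br)=C(OC)C(=O)C(Br)=C1OC | intermediate
3 | 2,5-dibromo-3,6-dimethoxybenzene-1,4-diol | Oc1c(Br)c(OC)c(O)c(Br)c1OC | intermediate
4 | 1,4-dibromo-2,5-dimethoxy-3,6-bis(methoxymethoxy)benzene | COCOc1c(Br)c(OC)c(OCOC)c(Br)c1OC | intermediate
5 | 2,2-dimethylbut-3-enoic acid | C=CC(C)(C)C(=O)O | starting material
6 | dilithium 3,3-dimethylpent-4-ene-2,2-diolate (not isolated) | C=CC(C)(C)C(C)([O-])[O-].[Li+].[Li+] | intermediate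
7 | 3,3-dimethylpent-4-en-2-one | C=CC(C)(C)C(C)=O | intermediate
8 | 1-[4-bromo-2,5-dimethoxy-3,6-bis(methoxymethoxy)phenyl]-3,3-dimethylpent-4-en-2-one | C=CC(C)(C)C(=O)Cc1c(OC)c(OCOC)c(Br)c(OC)c1OCOC | intermediate
9 | prenyl bromide (1-bromo-3-methylbut-2-ene) | CC(C)=CCBr | starting material
10 | potassium enolate of 8 (not isolated) | C=CC(C)(C)C([O-])=Cc1c(OC)c(OCOC)c(Br)c(OC)c1OCOC.[K+] | intermediate
11 | (±)-5-[4-bromo-2,5-dimethoxy-3,6-bis(methoxymethoxy)phenyl]-3,3,8-trimethylnona-1,7-dien-4-one | C=CC(C)(C)C(=O)C(CC=C(C)C)c1c(OC)c(OCOC)c(Br)c(OC)c1OCOC | intermediate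
12 | secondary ozonide of 11 (3,3-dimethyl-1,2,4-trioxolane at the former trisubstituted alkene, not isolated) | C=CC(C)(C)C(=O)C(CC1OOC(C)(C)O1)c2c(OC)c(OCOC)c(Br)c(OC)c2OCOC | intermediate
13 | (±)-3-[4-bromo-2,5-dimethoxy-3,6-bis(methoxymethoxy)phenyl]-5,5-dimethyl-4-oxohept-6-enal | C=CC(C)(C)C(=O)C(CC=O)c1c(OC)c(OCOC)c(Br)c(OC)c1OCOC | intermediate
14 | 3-[4-bromo-2,5-dimethoxy-3,6-bis(methoxymethoxy)phenyl]-2-(2-methylbut-3-en-2-yl)-1H-pyrrole | C=CC(C)(C)c1[nH]ccc1-c1c(OC)c(OCOC)c(Br)c(OC)c1OCOC | intermediate
15 | 1-tosylindole-3-boronic acid | Cc1ccc(cc1)S(=O)(=O)n1cc(B(O)O)c2ccccc12 | starting material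
16 | 3-{2,5-dimethoxy-3,6-bis(methoxymethoxy)-4-[2-(2-methylbut-3-en-2-yl)-1H-pyrrol-3-yl]phenyl}-1-tosylindole | C=CC(C)(C)c1[nH]ccc1-c1c(OC)c(OCOC)c(-c2cn(S(=O)(=O)c3ccc(C)cc3)c3ccccc23)c(OC)c1OCOC | intermediate
17 | 4,5-dibromopyrrole derived from 16 | C=CC(C)(C)c1[nH]c(Br)c(Br)c1-c1c(OC)c(OCOC)c(-c2cn(S(=O)(=O)c3ccc(C)cc3)c3ccccc23)c(OC)c1OCOC | intermediate
18 | 2,3-dibromopropene | C=C(Br)CBr | starting material
19 | 2-methylprop-1-enylmagnesium bromide (THF solution) | CC(C)=C[Mg]Br | starting material
20 | 2-bromo-5-methylhexa-1,4-diene | C=C(Br)CC=C(C)C | intermediate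
21 | (5-methylhexa-1,4-dien-2-yl)magnesium bromide (not isolated) | C=C([Mg]Br)CC=C(C)C | intermediate
22 | 4,4,5,5-tetramethyl-2-(5-methylhexa-1,4-dien-2-yl)-1,3,2-dioxaborolane | C=C(CC=C(C)C)B1OC(C)(C)C(C)(C)O1 | intermediate
23 | 4-bromo-5-(5-methylhexa-1,4-dien-2-yl)pyrrole derived from 17 | C=CC(C)(C)c1[nH]c(C(=C)CC=C(C)C)c(Br)c1-c1c(OC)c(OCOC)c(-c2cn(S(=O)(=O)c3ccc(C)cc3)c3ccccc23)c(OC)c1OCOC | intermediate
24 | chloroacetaldehyde dimethyl acetal | COC(CCl)OC | starting material
25 | sodium methoxyacetylide (not isolated) | COC#[C-].[Na+] | intermediate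
26 | methoxyacetylene | COC#C | intermediate
27 | (E)-2-(2-methoxyvinyl)-4,4,5,5-tetramethyl-1,3,2-dioxaborolane | CO/C=C/B1OC(C)(C)C(C)(C)O1 | intermediate
28 | tetrasubstituted pyrrole with C5 dienyl and C4 (E)-methoxyvinyl arms (key-step precursor) | C=CC(C)(C)c1[nH]c(C(=C)CC=C(C)C)c(/C=C/OC)c1-c1c(OC)c(OCOC)c(-c2cn(S(=O)(=O)c3ccc(C)cc3)c3ccccc23)c(OC)c1OCOC | intermediate
29 | (±)-5-methoxy-5,6-dihydro-1H-indole from ring closure of 28 (not isolated) | C=CC(C)(C)C1=C(c2c(OC)c(OCOC)c(-c3cn(S(=O)(=O)c4ccc(C)cc4)c4ccccc34)c(OC)c2OCOC)C2=CC(OC)CC(CC=C(C)C)=C2N1 | intermediate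
30 | protected bis-indolyl hydroquinone (two MOM ethers, N-tosyl on indole B; key-step product) | C=CC(C)(C)c1[nH]c2c(CC=C(C)C)cccc2c1-c1c(OC)c(OCOC)c(-c2cn(S(=O)(=O)c3ccc(C)cc3)c3ccccc23)c(OC)c1OCOC | intermediate
31 | bis-MOM hydroquinone with both indole N–H free | C=CC(C)(C)c1[nH]c2c(CC=C(C)C)cccc2c1-c1c(OC)c(OCOC)c(-c2c[nH]c3ccccc23)c(OC)c1OCOC | intermediate
32 | free bis-indolyl dimethoxyhydroquinone (not isolated) | C=CC(C)(C)c1[nH]c2c(CC=C(C)C)cccc2c1-c1c(OC)c(O)c(-c2c[nH]c3ccccc23)c(OC)c1O | intermediate
33 | CNP0163342.0, 2-(1H-indol-3-yl)-3,6-dimethoxy-5-[2-(2-methylbut-3-en-2-yl)-7-(3-methylbut-2-enyl)-1H-indol-3-yl]-1,4-benzoquinone | C=CC(C)(C)c1[nH]c2c(CC=C(C)C)cccc2c1C1=C(OC)C(=O)C(c2c[nH]c3ccccc23)=C(OC)C1=O | target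

## Step count and risks

Total step count: 19.
Longest linear sequence: 14 steps (1–3, 5–10, 13, 16–19).

**Risk 1, step 17**
- The closure may be too slow at temperatures that the heat- and acid-sensitive 2-alkenylpyrrole and enol ether tolerate, so that polymerisation or ene reactions take over.
- A hydrogen shift in the dihydroindole may also restore the pyrrole without expelling methanol.
- The fallback forms the same C5–C6 bond by a polar path instead of a pericyclic one. It sets out from 28. Catalytic PPTS or camphorsulfonic acid in toluene at 40–60 °C protonates the enol ether at the carbon next to the pyrrole. The exocyclic methylene carbon of the 2-alkenylpyrrole then attacks the resulting oxocarbenium ion (Prins-type cationic cyclisation). Proton loss gives the 5-methoxy-4,5-dihydroindole F1, whose allylic methoxy group leaves under the same acid. The sequence returns to the route at 30.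

**Risk 2, step 16 (and the preceding step 13)**
- Oxidative addition at the shielded, electron-rich C4–Br bond may be slow.
- The N–H bromopyrrole may suffer protodebromination.
- The pendant prenyl alkene may insert into the C4–palladium bond (intramolecular Heck reaction) before transmetalation.
- The fallback brings in the C4 carbon by electrophilic formylation and olefination, so that no palladium ever sits on C4. It sets out from 16.
  - NCS (1 equiv, THF, −78 °C) gives the 5-chloropyrrole F2.
  - Vilsmeier–Haack formylation (POCl3, DMF, 0 °C → rt) at the only free position gives the 5-chloro-4-formylpyrrole F3.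
  - Suzuki coupling of this activated β-chloro enal unit with 22 (Pd(OAc)2, SPhos, K3PO4) gives the 5-dienylpyrrole-4-carbaldehyde F4.
  - Wittig olefination with excess MeOCH=PPh3 (from (methoxymethyl)triphenylphosphonium chloride and KHMDS) gives the enol ether.
  - The (E) isomer is separated, and the sequence returns to the route at 28.

**Risk 3, step 5**
- Oxidative addition into the di-ortho-alkoxy bromide may be sluggish.
- Both bromides may couple.
- A Heck reaction may occur at the vinyl group of 7.
- The fallback desymmetrises by stoichiometric metalation and builds the ketone from the aldehyde level. It sets out from 4.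
  - n-BuLi (1 equiv, THF, −78 °C), then ethylene oxide and BF3·OEt2, give the 2-arylethanol F5.
  - Dess–Martin oxidation gives the arylacetaldehyde F6.
  - Barbier addition of prenyl bromide with indium powder (THF–H2O), which attacks through the γ-carbon, gives the reverse-prenyl carbinol F7.
  - A second Dess–Martin oxidation returns to the route at 8.

## Further compounds

F1 | step 17 | (±)-5-methoxy-4,5-dihydro-1H-indole analogue of 30 (C4H2, C5H(OMe), C6=C7) | C=CC(C)(C)c1[nH]c2C(CC=C(C)C)=CC(OC)Cc2c1-c3c(OC)c(OCOC)c(-c4cn(S(=O)(=O)c5ccc(C)cc5)c5ccccc45)c(OC)c3OCOC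
F2 | step 16 | 5-chloropyrrole derived from 16 | C=CC(C)(C)c1[nH]c(Cl)cc1-c1c(OC)c(OCOC)c(-c2cn(S(=O)(=O)c3ccc(C)cc3)c3ccccc23)c(OC)c1OCOC
F3 | step 16 | 5-chloro-4-formylpyrrole derived from 16 | C=CC(C)(C)c1[nH]c(Cl)c(C=O)c1-c1c(OC)c(OCOC)c(-c2cn(S(=O)(=O)c3ccc(C)cc3)c3ccccc23)c(OC)c1OCOC
F4 | step 16 | 5-(5-methylhexa-1,4-dien-2-yl)pyrrole-4-carbaldehyde derived from 16 | C=CC(C)(C)c1[nH]c(C(=C)CC=C(C)C)c(C=O)c1-c1c(OC)c(OCOC)c(-c2cn(S(=O)(=O)c3ccc(C)cc3)c3ccccc23)c(OC)c1OCOC
F5 | step 5 | 2-[4-bromo-2,5-dimethoxy-3,6-bis(methoxymethoxy)phenyl]ethanol | OCCc1c(OC)c(OCOC)c(Br)c(OC)c1OCOC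
F6 | step 5 | 2-[4-bromo-2,5-dimethoxy-3,6-bis(methoxymethoxy)phenyl]acetaldehyde | O=CCc1c(OC)c(OCOC)c(Br)c(OC)c1OCOC
F7 | step 5 | (±)-1-[4-bromo-2,5-dimethoxy-3,6-bis(methoxymethoxy)phenyl]-3,3-dimethylpent-4-en-2-ol | C=CC(C)(C)C(O)Cc1c(OC)c(OCOC)c(Br)c(OC)c1OCOC
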